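## Structural features

The target is an achiral diaryl ether. Ring A is a methyl benzoate with the ester on C1, a prenyl ether on C2, a methyl group on C4 and the bridging oxygen on C6. Ring B carries the bridging oxygen on C1', a hydroxymethyl group on C2', a methoxy group on C4' and a second prenyl ether on C6'. There is no stereocentre, so the synthesis has to control only regiochemistry and chemoselectivity. The fragile groups are the two aryl prenyl ethers (cleaved by acid, rearranged by strong heating, and nucleophilic at the alkene), the benzylic alcohol, and the electron-rich ring B; the ester is shielded by two ortho substituents. The real difficulty is twofold. The C6–O–C1' bond joins carbons with ortho substituents on both rings (the ester on C1; C2' and C6' on ring B), which is unfavourable for a direct aryl ether coupling. Ring B also holds three oxygens (C1', C4', C6') that each need a different substituent. The key step uses the fact that the C4' and C6' oxygens are meta and the C1' oxygen sits next to C6'. C6' can then come from a cyclobutenone carbonyl, C1' from the sp3 ring carbon that bears the aryloxy group, C2' and C3' from the enone carbons, and C5' and C4' from the two carbons of a silyl ynol ether.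

## Logic of the disconnections

**22 ⇒ 21.** The O–CH3 bond on C4' is cut. The two hydroxyls of 21 differ in acidity by several pKa units, so no protecting group is needed. The forward step must alkylate only the phenoxide, which calls for a weak base.

**21 ⇒ 20.** The two O–Si bonds (C4' oxygen and benzylic oxygen) are cut together. Both silyl groups respond to fluoride, so one operation exposes both hydroxyls. The forward step must leave the prenyl ethers and the ester untouched.

**20 ⇒ 19 + 2.** The O–C bond of the C6' prenyl ether is cut. In 19 the C6' oxygen is the only free phenol, so the forward step has no site-selectivity problem. It must, however, be mild enough not to cleave or transfer the aryl silyl ether on C4'.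

**19 ⇒ 10 + 14.** Ring B is taken apart at C6'–C5' and C4'–C3'; the C6'–C1' bond is broken and re-formed within the same step. This removes the whole of ring B and leaves a four-membered enone and a two-carbon ynol ether. The hindered diaryl ether becomes an ether between a phenol and an sp3 carbon, and the three ring B oxygens emerge already differentiated as ether, free phenol and silyl ether. The forward step needs the unsubstituted alkyne carbon to bond to the ketene carbonyl carbon. It also needs a temperature below that at which aryl prenyl ethers rearrange.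

**14 ⇒ 11.** The O–Si and C–O bonds of the ynol ether are cut, which leads back to acetylene, an oxygen-transfer reagent and a silyl triflate. Compound 14 is not an article of commerce, so its preparation is part of the route. The forward step must hold the monolithium acetylide intact and silylate the ynolate on oxygen.

**10 ⇒ 5 + 6.** The cyclobutenone is cut at C1–C2 and C3–C4 (cyclobutenone locants), a [2+2] retron; the carbonyl oxygen comes from water. This reduces the strained ring to an aryloxyacetamide and a terminal alkyne. The forward step must place the silyloxymethyl group on C3, which the polarity of a terminal alkyne ensures. The alkyne must also win against the prenyl alkene of 5 for the keteniminium ion, which is arranged by a large excess of 6.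

**5 ⇒ 3 + 4.** The O–CH2 bond is cut, a phenol alkylation with an α-chloroamide. The forward step must alkylate a hydrogen-bonded salicylate hydroxyl, so it needs a polar solvent and iodide catalysis.

**3 ⇒ 1 + 2.** One O–prenyl bond is cut. The two hydroxyls of 1 are equivalent, so the forward step must stop after one alkylation. This is helped by the hydrogen bond that the remaining hydroxyl forms with the ester.

## Other disconnections considered

**Alternative 1:** Ring A is cut at C1–C6 and C4–C5.
- Forward step: methyl 4-acetoxy-6-methyl-2-oxo-2H-pyran-3-carboxylate A2 would act as an electron-poor diene toward the ethynyl ether A3 of the ring B phenol A4. The alkyne adds across C3 and C6 of the pyrone and the bridged lactone loses CO2 to give the diaryl ether acetate A1.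
- In favour: the polarity is matched (the terminal alkyne carbon of A3 should bond to pyrone C6, the oxygen-bearing carbon to C3 next to the ester), and loss of CO2 makes the aromatisation irreversible. The bridging oxygen is again attached before the ring it ends on exists. No strained four-membered intermediate is involved; on handling of intermediates this alternative is the better one.
- Against: A4 must first be made with all three ring B oxygen substituents in place, which is the problem the chosen plan solves within its key step. A3 must be made from a hindered phenol. The pyrone carries a methyl group on the reacting C6 and a donor acyloxy group on C4, so the cycloaddition is likely to need temperatures at which the C6' prenyl ether of ring B could rearrange.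
- Comparison: both are thermal pericyclic cascades that end in aromatisation. After the key step both need three operations (here acetate cleavage, prenylation, desilylation), so they are equal on that count. Before the key step this alternative is longer, and it leaves the regiochemistry of ring B to classical arene chemistry.

**Alternative 2:** Ring B is cut at C1'–C2' and C4'–C5'.
- Forward step: the enolate of the allyl 2-aryloxy-3-oxobutanoate A6 (from 3 and an allyl 2-haloacetoacetate) would add to the β-carbon of methyl 4,4-diethoxybut-2-ynoate A7. The acetyl methyl enolate would then close onto the ynoate ester to give the cyclohexenedione A5. Deallylation with Pd(PPh3)4 (zerovalent palladium) and decarboxylation would aromatise it to the resorcinol acetal A8.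
- In favour: the chemistry is ionic and runs at or below room temperature, so the prenyl ether is not exposed to heat. No ynol ether and no strained ring are needed; on reagent availability this alternative is the better one. The aryl ether bond is again made by alkylating a phenol at sp3 carbon, which is equal to the chosen plan.
- Against: the Michael donor is a hindered tertiary enolate that must form a quaternary carbon. Only one alkene geometry of the adduct can cyclise. O-cyclisation to a pyrone and retro-Claisen cleavage of the non-enolisable β-keto ester compete. A8 shows two free phenols on C4' and C6' that must then be told apart. The acetal must be hydrolysed with acid in the presence of two prenyl ethers and the aldehyde reduced.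
- Comparison: this alternative needs about five operations after its key step against three, and it gives up the built-in differentiation of the ring B oxygens.

**Alternative 3:** Ring A is cut at C2–C3.
- Forward step: base would remove a proton from a terminal methyl of the dienyl malonate A10. The resulting carbon attacks one malonate ester, methoxide leaves, and tautomerisation gives the salicylate A9.
- In favour: both reacting termini are doubly degenerate (two methyls, two esters), so alkene geometry cannot block the closure. The conditions are mild. A9 is only a prenylation and a desilylation away from the target, two operations against three; on the end game this alternative is the better one.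
- Against: A10 has to be made by adding the di-ortho-substituted phenol A4 to a hindered vinylogous acid chloride A11 and expelling chloride. The aryloxide is itself a leaving group from A10 once methoxide is released. A4 again has to be made first with three different oxygens placed by arene chemistry.
- Comparison: the alternative is milder and shorter after the key step. It is longer overall and leaves the ring B substitution pattern unsolved.

Key step: step 5

**Remarks before the steps**
- Locants: ring A has C1 (ester carbon), C2 (prenyloxy), C4 (methyl), C6 (bridging oxygen). Ring B has C1' (bridging oxygen), C2' (CH2O), C4', C6'. "ArA" denotes 2-(methoxycarbonyl)-5-methyl-3-(3-methylbut-2-enyloxy)phenyl.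
- The atom mapping from 10 and 14 to 19 was checked against the target and is consistent. No structure needed correction.
- Compounds 9, 10, 16 and 18 each have one stereocentre and are racemic. It is erased when ring B aromatises.
- Assumption: tert-butyldimethyl(prop-2-ynyloxy)silane 6 is taken as a catalogue compound. If it is not to hand, one silylation of propargyl alcohol supplies it.
- Design points: 14 is made in the route (step 4). Step 3 uses a fivefold excess of 6. Step 5 is capped at 110 °C and uses excess 14. Step 6 is run in acetone to protect the aryl silyl ether.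

## Steps

**Step 1**
Reactants: 1 methyl 2,6-dihydroxy-4-methylbenzoate; 2 1-bromo-3-methylbut-2-ene (prenyl bromide)
Product: 3 methyl 2-hydroxy-4-methyl-6-(3-methylbut-2-enyloxy)benzoate
Conditions: 2 (1.05 equiv), K2CO3 (1.1 equiv), acetone, 45 °C
Reagents that add atoms: none
Why: Williamson ether synthesis; the two hydroxyls of 1 are equivalent, and after the first alkylation the remaining one is held in a hydrogen bond to the ester carbonyl, which should slow a second alkylation. K2CO3 in acetone should favour O- over C-prenylation.

**Step 2**
Reactants: 3 methyl 2-hydroxy-4-methyl-6-(3-methylbut-2-enyloxy)benzoate; 4 2-chloro-N,N-dimethylacetamide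
Product: 5 methyl 2-[2-(dimethylamino)-2-oxoethoxy]-4-methyl-6-(3-methylbut-2-enyloxy)benzoate
Conditions: 4 (1.3 equiv), K2CO3 (2 equiv), KI (0.1 equiv), DMF, 70 °C
Reagents that add atoms: none
Why: Williamson etherification of the hydrogen-bonded salicylate hydroxyl with a reactive α-haloamide; iodide exchange (Finkelstein) and the polar solvent make up for the low nucleophilicity of the phenoxide, and no other nucleophilic site is left.

**Step 3**
Reactants: 5 methyl 2-[2-(dimethylamino)-2-oxoethoxy]-4-methyl-6-(3-methylbut-2-enyloxy)benzoate; 6 tert-butyldimethyl(prop-2-ynyloxy)silane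
Product: 10 racemic 4-(ArA-oxy)-3-(tert-butyldimethylsilyloxymethyl)cyclobut-2-enone, via triflyloxyiminium triflate 7 (not isolated), via keteniminium triflate 8 (not isolated), via cyclobuteniminium triflate 9 (not isolated)
Conditions: Tf2O (1.2 equiv), 6 (5 equiv), 2,4,6-collidine (1.3 equiv, slow addition), CH2Cl2, −20 °C → 40 °C; then sat. aq. NaHCO3, rt
Reagents that add atoms: water, O
Why: Tf2O activates the tertiary amide to 7, collidine eliminates it to keteniminium ion 8, and a Ghosez keteniminium–alkyne [2+2] cycloaddition with 6 gives 9, which is hydrolysed to the enone. The terminal alkyne carbon bonds to the iminium carbon (the more substituted vinyl cation is formed), which places the silyloxymethyl group on C3 and the aryloxy carbon on C4; the new C4 centre is racemic. The fivefold excess of 6 is meant to outrun capture of 8 by the prenyl alkene.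

**Step 4**
Reactants: 11 ethyne (acetylene)
Product: 14 triisopropylsilyloxyethyne, via lithium acetylide 12 (not isolated), via lithium ethynolate 13 (not isolated)
Conditions: HC≡CH (excess), n-BuLi (1.0 equiv), THF, −78 °C; t-BuOOLi [from t-BuOOH and LiN(SiMe3)2, THF, −78 °C], −78 → −10 °C; i-Pr3SiOTf, −78 → 0 °C; pentane, cold aq. NaHCO3
Reagents that add atoms: tert-butyl hydroperoxide, CC(C)(C)OO; triisopropylsilyl trifluoromethanesulfonate, CC(C)[Si](C(C)C)(C(C)C)OS(=O)(=O)C(F)(F)F
Why: Electrophilic oxygen transfer from lithium tert-butyl peroxide to a lithium acetylide is a known route to lithium ynolates, and the bulky silyl triflate should silylate oxygen rather than carbon. Excess acetylene and low temperature are meant to keep 12 from disproportionating.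

**Step 5**
Reactants: 10 racemic 4-(ArA-oxy)-3-(tert-butyldimethylsilyloxymethyl)cyclobut-2-enone; 14 triisopropylsilyloxyethyne
Product: 19 methyl 2-[2-(tert-butyldimethylsilyloxymethyl)-6-hydroxy-4-(triisopropylsilyloxy)phenoxy]-4-methyl-6-(3-methylbut-2-enyloxy)benzoate, via aryloxy vinylketene 15 (not isolated), via vinylcyclobutenone 16 (not isolated), via dienylketene 17 (not isolated), via cyclohexadienone 18 (not isolated)
Conditions: 14 (2.5 equiv), toluene (0.1 M), argon, 80 °C → 110 °C
Reagents that add atoms: none
Why: This is a Danheiser benzannulation, the known reaction of cyclobutenones with silyloxyalkynes to give resorcinol monosilyl ethers. Heating opens 10 by conrotatory 4π electrocyclic cleavage of the C1–C4 bond to vinylketene 15; the aryloxy donor turns outward, so the terminus keeps its hydrogen on the inside. Ketene 15 then undergoes [2+2] cycloaddition with 14, in which the nucleophilic unsubstituted alkyne carbon bonds to the ketene carbonyl carbon (C6'–C5') and the oxygen-bearing alkyne carbon bonds to the former C2 (C4'–C3'), giving 16. A second reversible 4π opening gives dienylketene 17, and the isomer with the vinyl group turned inward closes ring B by a thermally allowed disrotatory 6π electrocyclisation between the ketene carbon and the aryloxy-bearing terminus (C6'–C1') to give 18. Tautomerisation of 18 gives the phenol; this removes the only stereocentre, so no stereocontrol is needed. The regiochemistry rests on the polarity of the ynol ether, which makes its CH carbon the nucleophile. Chemoselectivity over the prenyl alkenes rests on the much higher ketenophilicity of 14 and its excess, which should also limit acylation of the product phenol by 15. The ceiling of 110 °C keeps the aryl prenyl ether below the temperature at which a Claisen rearrangement is expected.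

**Step 6**
Reactants: 19 methyl 2-[2-(tert-butyldimethylsilyloxymethyl)-6-hydroxy-4-(triisopropylsilyloxy)phenoxy]-4-methyl-6-(3-methylbut-2-enyloxy)benzoate; 2 1-bromo-3-methylbut-2-ene
Product: 20 methyl 2-[2-(tert-butyldimethylsilyloxymethyl)-6-(3-methylbut-2-enyloxy)-4-(triisopropylsilyloxy)phenoxy]-4-methyl-6-(3-methylbut-2-enyloxy)benzoate
Conditions: 2 (1.5 equiv), K2CO3 (2 equiv), acetone, 50 °C
Reagents that add atoms: none
Why: Williamson ether synthesis on the only free phenol; K2CO3 in dry acetone is mild enough that the hindered aryl triisopropylsilyl ether and the alkyl silyl ether should stay in place.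

**Step 7**
Reactants: 20 methyl 2-[2-(tert-butyldimethylsilyloxymethyl)-6-(3-methylbut-2-enyloxy)-4-(triisopropylsilyloxy)phenoxy]-4-methyl-6-(3-methylbut-2-enyloxy)benzoate
Product: 21 methyl 2-[4-hydroxy-2-(hydroxymethyl)-6-(3-methylbut-2-enyloxy)phenoxy]-4-methyl-6-(3-methylbut-2-enyloxy)benzoate
Conditions: Bu4NF (3 equiv), THF, argon, 0 °C → rt; aq. NH4Cl
Reagents that add atoms: none
Why: Fluoride-driven cleavage of both Si–O bonds (formation of the strong Si–F bond); prenyl ethers, the diaryl ether and the doubly ortho-substituted ester are inert to fluoride.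

**Step 8**
Reactants: 21 methyl 2-[4-hydroxy-2-(hydroxymethyl)-6-(3-methylbut-2-enyloxy)phenoxy]-4-methyl-6-(3-methylbut-2-enyloxy)benzoate
Product: 22 methyl 2-[2-(hydroxymethyl)-4-methoxy-6-(3-methylbut-2-enyloxy)phenoxy]-4-methyl-6-(3-methylbut-2-enyloxy)benzoate
Conditions: MeI (1.5 equiv), K2CO3 (1.5 equiv), acetone, rt
Reagents that add atoms: iodomethane, CI
Why: Williamson O-methylation; K2CO3 deprotonates the C4' phenol but not the benzylic alcohol, so only the phenoxide should be alkylated.

## Compound list

1 | methyl 2,6-dihydroxy-4-methylbenzoate | COC(=O)c1c(O)cc(C)cc1O | starting material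
2 | 1-bromo-3-methylbut-2-ene (prenyl bromide) | CC(C)=CCBr | starting material
3 | methyl 2-hydroxy-4-methyl-6-(3-methylbut-2-enyloxy)benzoate | COC(=O)c1c(O)cc(C)cc1OCC=C(C)C | intermediate
4 | 2-chloro-N,N-dimethylacetamide | CN(C)C(=O)CCl | starting material
5 | methyl 2-[2-(dimethylamino)-2-oxoethoxy]-4-methyl-6-(3-methylbut-2-enyloxy)benzoate | COC(=O)c1c(OCC=C(C)C)cc(C)cc1OCC(=O)N(C)C | intermediate
6 | tert-butyldimethyl(prop-2-ynyloxy)silane | C#CCO[Si](C)(C)C(C)(C)C | starting material
7 | [2-(ArA-oxy)-1-(trifluoromethylsulfonyloxy)ethylidene]dimethylammonium triflate | COC(=O)c1c(OCC=C(C)C)cc(C)cc1OCC(OS(=O)(=O)C(F)(F)F)=[N+](C)C.[O-]S(=O)(=O)C(F)(F)F | intermediate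
8 | [2-(ArA-oxy)ethenylidene]dimethylammonium triflate (keteniminium salt) | COC(=O)c1c(OCC=C(C)C)cc(C)cc1OC=C=[N+](C)C.[O-]S(=O)(=O)C(F)(F)F | intermediate
9 | racemic [4-(ArA-oxy)-3-(tert-butyldimethylsilyloxymethyl)cyclobut-2-enylidene]dimethylammonium triflate | COC(=O)c1c(OCC=C(C)C)cc(C)cc1OC1C(=[N+](C)C)C=C1CO[Si](C)(C)C(C)(C)C.[O-]S(=O)(=O)C(F)(F)F | intermediate
10 | racemic 4-(ArA-oxy)-3-(tert-butyldimethylsilyloxymethyl)cyclobut-2-enone | COC(=O)c1c(OCC=C(C)C)cc(C)cc1OC1C(=O)C=C1CO[Si](C)(C)C(C)(C)C | intermediate
11 | ethyne (acetylene) | C#C | starting material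
12 | lithium acetylide | [Li+].[C-]#C | intermediate
13 | lithium ethynolate | [Li+].[O-]C#C | intermediate
14 | triisopropylsilyloxyethyne | C#CO[Si](C(C)C)(C(C)C)C(C)C | intermediate
15 | (Z)-4-(ArA-oxy)-3-(tert-butyldimethylsilyloxymethyl)buta-1,3-dien-1-one (aryloxy trans to the ketene CH) | COC(=O)c1c(OCC=C(C)C)cc(C)cc1O/C=C(/C=C=O)CO[Si](C)(C)C(C)(C)C | intermediate
16 | racemic 4-[(Z)-2-(ArA-oxy)-1-(tert-butyldimethylsilyloxymethyl)ethenyl]-3-(triisopropylsilyloxy)cyclobut-2-enone | COC(=O)c1c(OCC=C(C)C)cc(C)cc1O/C=C(/C1C(=O)C=C1O[Si](C(C)C)(C(C)C)C(C)C)CO[Si](C)(C)C(C)(C)C | intermediate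
17 | (3E,5Z)-6-(ArA-oxy)-5-(tert-butyldimethylsilyloxymethyl)-3-(triisopropylsilyloxy)hexa-1,3,5-trien-1-one | COC(=O)c1c(OCC=C(C)C)cc(C)cc1O/C=C(CO[Si](C)(C)C(C)(C)C)/C=C(\C=C=O)O[Si](C(C)C)(C(C)C)C(C)C | intermediate
18 | racemic 6-(ArA-oxy)-5-(tert-butyldimethylsilyloxymethyl)-3-(triisopropylsilyloxy)cyclohexa-2,4-dienone | COC(=O)c1c(OCC=C(C)C)cc(C)cc1OC1C(=O)C=C(O[Si](C(C)C)(C(C)C)C(C)C)C=C1CO[Si](C)(C)C(C)(C)C | intermediate
19 | methyl 2-[2-(tert-butyldimethylsilyloxymethyl)-6-hydroxy-4-(triisopropylsilyloxy)phenoxy]-4-methyl-6-(3-methylbut-2-enyloxy)benzoate | COC(=O)c1c(OCC=C(C)C)cc(C)cc1Oc1c(CO[Si](C)(C)C(C)(C)C)cc(O[Si](C(C)C)(C(C)C)C(C)C)cc1O | intermediate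
20 | methyl 2-[2-(tert-butyldimethylsilyloxymethyl)-6-(3-methylbut-2-enyloxy)-4-(triisopropylsilyloxy)phenoxy]-4-methyl-6-(3-methylbut-2-enyloxy)benzoate | COC(=O)c1c(OCC=C(C)C)cc(C)cc1Oc1c(CO[Si](C)(C)C(C)(C)C)cc(O[Si](C(C)C)(C(C)C)C(C)C)cc1OCC=C(C)C | intermediate
21 | methyl 2-[4-hydroxy-2-(hydroxymethyl)-6-(3-methylbut-2-enyloxy)phenoxy]-4-methyl-6-(3-methylbut-2-enyloxy)benzoate | COC(=O)c1c(OCC=C(C)C)cc(C)cc1Oc1c(CO)cc(O)cc1OCC=C(C)C | intermediate
22 | methyl 2-[2-(hydroxymethyl)-4-methoxy-6-(3-methylbut-2-enyloxy)phenoxy]-4-methyl-6-(3-methylbut-2-enyloxy)benzoate | COC(=O)c1c(OCC=C(C)C)cc(C)cc1Oc1c(CO)cc(OC)cc1OCC=C(C)C | target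

## Step count and least certain steps

Total: 8 steps. Longest linear sequence: 7 steps (1, 2, 3, 5, 6, 7, 8); step 4 supplies the second component of step 5.

**Step 5 (key step).** The most likely failure is loss of the terminal silyl ynol ether during heating, by oxygen-to-carbon silyl migration or self-condensation, before the vinylketene has formed. Acylation of the newly formed phenol by the vinylketene would add to the loss. The fallback re-plans the annulation around an alkyl ynol ether; it sets out from 10 and returns at 22. Commercial 2-chloro-1,1-dimethoxyethane is treated with NaNH2 in liquid NH3 (loss of HCl and methanol) to give methoxyethyne F1, which is kept as a cold solution. Heating 10 with F1 in toluene in a sealed vessel at 80–100 °C should give, by the same cascade, methyl 2-[2-(tert-butyldimethylsilyloxymethyl)-6-hydroxy-4-methoxyphenoxy]-4-methyl-6-(3-methylbut-2-enyloxy)benzoate F2, in which C4' already carries the methyl ether. Prenylation with 2 and K2CO3 in acetone gives methyl 2-[2-(tert-butyldimethylsilyloxymethyl)-4-methoxy-6-(3-methylbut-2-enyloxy)phenoxy]-4-methyl-6-(3-methylbut-2-enyloxy)benzoate F3, and Bu4NF in THF removes the one silyl group to give 22. The price is a low-boiling reagent that tends to polymerise and must be made with sodium amide. The gain is that no silyl shift is possible and the end game is one operation shorter.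

**Step 3.** The most likely failure is capture of keteniminium ion 8 by the trisubstituted alkene of a prenyl ether in a second molecule, leading to oligomers in spite of the excess of 6. The fallback keeps the prenyl group off ring A until the strong electrophile has been used; it sets out from 1 and returns at 20. Compound 1 is mono-alkylated with 4 (K2CO3, KI, DMF) to methyl 2-[2-(dimethylamino)-2-oxoethoxy]-6-hydroxy-4-methylbenzoate F4. This is acetylated (Ac2O, pyridine) to methyl 2-acetoxy-6-[2-(dimethylamino)-2-oxoethoxy]-4-methylbenzoate F5. The conditions of step 3 should give racemic methyl 2-acetoxy-6-{[2-(tert-butyldimethylsilyloxymethyl)-4-oxocyclobut-2-enyl]oxy}-4-methylbenzoate F6, and the conditions of step 5 should give methyl 2-acetoxy-6-[2-(tert-butyldimethylsilyloxymethyl)-6-hydroxy-4-(triisopropylsilyloxy)phenoxy]-4-methylbenzoate F7. Aminolysis of the aryl acetate with pyrrolidine in CH2Cl2, which should spare the aryl silyl ether, gives methyl 2-[2-(tert-butyldimethylsilyloxymethyl)-6-hydroxy-4-(triisopropylsilyloxy)phenoxy]-6-hydroxy-4-methylbenzoate F8. Double prenylation with 2 and K2CO3 then gives 20. This also removes the prenyl ether from the heated step, at the cost of two more operations.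

**Step 4.** The most likely failure is disproportionation of monolithium acetylide to the insoluble dilithium salt while the mixture is warmed for the oxygen transfer, with partial C-silylation of the ynolate as a second risk. The fallback makes the triple bond by elimination instead of oxidising an acetylide. It replaces 11 as the two-carbon source and returns at 14. Cleavage of THF with n-BuLi gives lithium ethenolate, which is silylated with i-Pr3SiCl to triisopropyl(vinyloxy)silane F9. Bromine at −78 °C in pentane gives racemic (1,2-dibromoethoxy)triisopropylsilane F10, which is not stored; Et3N converts it to (Z)-(2-bromoethenyloxy)triisopropylsilane F11. Anti-elimination of HBr with LiN(i-Pr)2 (2.2 equiv, THF, −78 °C) and protonation of the resulting lithium alkynide should give 14. This is the classical dehydrohalogenation of a β-halovinyl ether to an ynol ether.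

**Step 6.** The most likely failure is attack of the phenoxide of 19 on silicon of the C4' aryl silyl ether (silyl transfer or cleavage) under the basic conditions, with C-prenylation at C5' as a second risk. The fallback avoids a free phenoxide; it sets out from 19 and returns at 20. A Mitsunobu etherification with 3-methylbut-2-en-1-ol, PPh3 and diisopropyl azodicarboxylate in THF at 0 °C forms the same ether under neutral conditions and makes no new intermediate.

## Further compounds

F1 | step 5 | methoxyethyne | COC#C
F2 | step 5 | methyl 2-[2-(tert-butyldimethylsilyloxymethyl)-6-hydroxy-4-methoxyphenoxy]-4-methyl-6-(3-methylbut-2-enyloxy)benzoate | COC(=O)c1c(OCC=C(C)C)cc(C)cc1Oc1c(CO[Si](C)(C)C(C)(C)C)cc(OC)cc1O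
F3 | step 5 | methyl 2-[2-(tert-butyldimethylsilyloxymethyl)-4-methoxy-6-(3-methylbut-2-enyloxy)phenoxy]-4-methyl-6-(3-methylbut-2-enyloxy)benzoate | COC(=O)c1c(OCC=C(C)C)cc(C)cc1Oc1c(CO[Si](C)(C)C(C)(C)C)cc(OC)cc1OCC=C(C)C
F4 | step 3 | methyl 2-[2-(dimethylamino)-2-oxoethoxy]-6-hydroxy-4-methylbenzoate | COC(=O)c1c(O)cc(C)cc1OCC(=O)N(C)C
F5 | step 3 | methyl 2-acetoxy-6-[2-(dimethylamino)-2-oxoethoxy]-4-methylbenzoate | COC(=O)c1c(OC(C)=O)cc(C)cc1OCC(=O)N(C)C
F6 | step 3 | racemic methyl 2-acetoxy-6-{[2-(tert-butyldimethylsilyloxymethyl)-4-oxocyclobut-2-enyl]oxy}-4-methylbenzoate | COC(=O)c1c(OC(C)=O)cc(C)cc1OC1C(=O)C=C1CO[Si](C)(C)C(C)(C)C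
F7 | step 3 | methyl 2-acetoxy-6-[2-(tert-butyldimethylsilyloxymethyl)-6-hydroxy-4-(triisopropylsilyloxy)phenoxy]-4-methylbenzoate | COC(=O)c1c(OC(C)=O)cc(C)cc1Oc1c(CO[Si](C)(C)C(C)(C)C)cc(O[Si](C(C)C)(C(C)C)C(C)C)cc1O
F8 | step 3 | methyl 2-[2-(tert-butyldimethylsilyloxymethyl)-6-hydroxy-4-(triisopropylsilyloxy)phenoxy]-6-hydroxy-4-methylbenzoate | COC(=O)c1c(O)cc(C)cc1Oc1c(CO[Si](C)(C)C(C)(C)C)cc(O[Si](C(C)C)(C(C)C)C(C)C)cc1O
F9 | step 4 | triisopropyl(vinyloxy)silane | C=CO[Si](C(C)C)(C(C)C)C(C)C
F10 | step 4 | racemic (1,2-dibromoethoxy)triisopropylsilane | BrCC(Br)O[Si](C(C)C)(C(C)C)C(C)C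
F11 | step 4 | (Z)-(2-bromoethenyloxy)triisopropylsilane | Br/C=C\O[Si](C(C)C)(C(C)C)C(C)C
F0 | step 6 | none | none
A1 | alternative 1 | methyl 2-acetoxy-6-[2-(tert-butyldimethylsilyloxymethyl)-4-methoxy-6-(3-methylbut-2-enyloxy)phenoxy]-4-methylbenzoate | COC(=O)c1c(OC(C)=O)cc(C)cc1Oc1c(CO[Si](C)(C)C(C)(C)C)cc(OC)cc1OCC=C(C)C
A2 | alternative 1 | methyl 4-acetoxy-6-methyl-2-oxo-2H-pyran-3-carboxylate | COC(=O)C1=C(OC(C)=O)C=C(C)OC1=O
A3 | alternative 1 | tert-butyl{[2-(ethynyloxy)-5-methoxy-3-(3-methylbut-2-enyloxy)phenyl]methoxy}dimethylsilane | C#COc1c(CO[Si](C)(C)C(C)(C)C)cc(OC)cc1OCC=C(C)C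
A4 | alternative 1 | 2-(tert-butyldimethylsilyloxymethyl)-4-methoxy-6-(3-methylbut-2-enyloxy)phenol | Oc1c(CO[Si](C)(C)C(C)(C)C)cc(OC)cc1OCC=C(C)C
A5 | alternative 2 | racemic allyl 1-(ArA-oxy)-2-(diethoxymethyl)-4,6-dioxocyclohex-2-ene-1-carboxylate | C=CCOC(=O)C1(Oc2cc(C)cc(OCC=C(C)C)c2C(=O)OC)C(C(OCC)OCC)=CC(=O)CC1=O
A6 | alternative 2 | racemic allyl 2-(ArA-oxy)-3-oxobutanoate | C=CCOC(=O)C(Oc1cc(C)cc(OCC=C(C)C)c1C(=O)OC)C(C)=O
A7 | alternative 2 | methyl 4,4-diethoxybut-2-ynoate | CCOC(OCC)C#CC(=O)OC
A8 | alternative 2 | methyl 2-[2-(diethoxymethyl)-4,6-dihydroxyphenoxy]-4-methyl-6-(3-methylbut-2-enyloxy)benzoate | COC(=O)c1c(OCC=C(C)C)cc(C)cc1Oc1c(C(OCC)OCC)cc(O)cc1O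
A9 | alternative 3 | methyl 2-[2-(tert-butyldimethylsilyloxymethyl)-4-methoxy-6-(3-methylbut-2-enyloxy)phenoxy]-6-hydroxy-4-methylbenzoate | COC(=O)c1c(O)cc(C)cc1Oc1c(CO[Si](C)(C)C(C)(C)C)cc(OC)cc1OCC=C(C)C
A10 | alternative 3 | dimethyl 2-{1-[2-(tert-butyldimethylsilyloxymethyl)-4-methoxy-6-(3-methylbut-2-enyloxy)phenoxy]-3-methylbut-2-enylidene}malonate | COC(=O)C(C(=O)OC)=C(Oc1c(CO[Si](C)(C)C(C)(C)C)cc(OC)cc1OCC=C(C)C)C=C(C)C
A11 | alternative 3 | dimethyl 2-(1-chloro-3-methylbut-2-enylidene)malonate | COC(=O)C(C(=O)OC)=C(Cl)C=C(C)C
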